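**Strategy.** Everything rests on disconnecting the C2–C3 bond of ring C. The β-aryloxy ketone unit O1–C2–C3–C4(=O) is read as the rearranged form of a cyclic enol acetal, a 2-aryl-4-methylene-1,3-benzodioxine, in which C2 is still an acetal carbon bound to O1 and to the future carbonyl oxygen; this skeleton comes directly from a salicylic acid and protected vanillin. A catalyst-controlled Petasis–Ferrier-type [1,3] O-to-C shift ionises the acetal at C2 (stabilised by the 4-oxygenated ring B), joins C3 to C2, closes ring C, unveils the C4 ketone and sets the C2 stereocentre in one operation. Ring A is assembled from resorcinol by directed metalations and one C–H borylation.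

Key step: step 10

Remark: the target stereodescriptor corresponds to (2S); flavanone numbering (O1, C2, C3, C4, C4a, C5–C8, C8a; ring A benzo, ring B 2-aryl, ring C pyranone) is used throughout.

Remark: the hand of the catalyst in step 10 is the one that delivers 2S; which enantiomer that is has to be established by experiment.

**Step 1**
Reactants: 1 resorcinol
Product: 2 1,3-bis(methoxymethoxy)benzene
Conditions: NaH, MOMCl, DMF, 0 °C to rt
Reagents that add atoms: chloromethyl methyl ether (MOMCl), COCCl
Why: Williamson-type O-alkylation of the bis-phenoxide gives the bis-MOM ether, whose two acetal oxygens later act as cooperative ortho-directing groups.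

**Step 2**
Reactants: 2 1,3-bis(methoxymethoxy)benzene
Product: 5 tert-butyl{2-[2,6-bis(methoxymethoxy)phenyl]ethoxy}dimethylsilane, via 2-lithio arene 3 (not isolated), via lithium alkoxide 4 (not isolated)
Conditions: n-BuLi, THF, 0 °C; ethylene oxide, −78 °C to rt; then TBSCl, DMF (co-solvent), rt
Reagents that add atoms: ethylene oxide, C1CO1; tert-butyldimethylsilyl chloride, CC(C)(C)[Si](C)(C)Cl; n-butyllithium, [Li]CCCC (lithium of 3 and 4 only)
Why: directed ortho-metalation occurs at the position flanked by both MOM ethers, the aryllithium opens ethylene oxide by SN2, and the resulting lithium alkoxide is silylated in the same flask.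

**Step 3**
Reactants: 5 tert-butyl{2-[2,6-bis(methoxymethoxy)phenyl]ethoxy}dimethylsilane
Product: 7 4-[2-(tert-butyldimethylsilyloxy)ethyl]-3,5-bis(methoxymethoxy)phenol, via aryl pinacol boronate 6 (not isolated)
Conditions: [Ir(OMe)(cod)]2 (1.5 mol%), 4,4'-di-tert-butyl-2,2'-bipyridine (3 mol%), B2pin2 (0.6 equiv), THF, 80 °C; then 30% H2O2, 1 M aq. NaOH, 0 °C
Reagents that add atoms: hydrogen peroxide, OO (the phenol oxygen); bis(pinacolato)diboron, CC1(C)OB(OC1(C)C)B1OC(C)(C)C(C)(C)O1 (boryl group of 6 only)
Why: sterically controlled iridium-catalysed C–H borylation should take the only ring C–H without an ortho substituent (para to the side chain), and oxidation of the C–B bond gives the phenol that becomes O1 (C–H borylation/oxidation).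

**Step 4**
Reactants: 7 4-[2-(tert-butyldimethylsilyloxy)ethyl]-3,5-bis(methoxymethoxy)phenol
Product: 8 tert-butyl{2-[4-(1-ethoxyethoxy)-2,6-bis(methoxymethoxy)phenyl]ethoxy}dimethylsilane (racemic at the acetal carbon)
Conditions: ethyl vinyl ether, PPTS (cat.), CH2Cl2, 0 °C to rt
Reagents that add atoms: ethyl vinyl ether, C=COCC
Why: acid-catalysed addition of the phenol to the vinyl ether gives a 1-ethoxyethyl acetal, which directs ortho-metalation like MOM but is far more acid-labile, so this oxygen can be freed selectively later.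

**Step 5**
Reactants: 8 tert-butyl{2-[4-(1-ethoxyethoxy)-2,6-bis(methoxymethoxy)phenyl]ethoxy}dimethylsilane
Product: 10 tert-butyl{2-[4-(1-ethoxyethoxy)-2,6-bis(methoxymethoxy)-3-(3-methylbut-2-en-1-yl)phenyl]ethoxy}dimethylsilane, via aryllithium 9 (not isolated)
Conditions: n-BuLi, TMEDA, THF, 0 °C; CuBr·SMe2 (10 mol%), prenyl bromide, −78 °C to rt
Reagents that add atoms: prenyl bromide, CC(C)=CCBr; n-butyllithium, [Li]CCCC (lithium of 9 only)
Why: directed ortho-metalation at one of the two equivalent C–H positions lying between the ethoxyethyl and a MOM acetal, followed by copper-catalysed SN2 allylation, should give the linear prenyl group next to the future O1.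

**Step 6**
Reactants: 10 tert-butyl{2-[4-(1-ethoxyethoxy)-2,6-bis(methoxymethoxy)-3-(3-methylbut-2-en-1-yl)phenyl]ethoxy}dimethylsilane
Product: 13 5-[2-(tert-butyldimethylsilyloxy)ethyl]-2-hydroxy-4,6-bis(methoxymethoxy)-3-(3-methylbut-2-en-1-yl)benzoic acid, via aryllithium 11 (not isolated), via 1-ethoxyethyl acid 12 (not isolated)
Conditions: n-BuLi, TMEDA, THF, −78 to −20 °C; CO2 (g), −78 °C; then 0.5 M aq. HCl to pH 3, THF, 0 °C, short contact
Reagents that add atoms: carbon dioxide, O=C=O; n-butyllithium, [Li]CCCC (lithium of 11 only)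
Why: directed ortho-metalation of the last ring C–H (held between two coordinating acetal oxygens) and carboxylation give the benzoic acid, and the acetaldehyde-derived acetal ortho to the new carboxyl group is hydrolysed with neighbouring-group assistance much faster than the formaldehyde-derived MOM acetals, freeing only the phenol next to the prenyl group.

**Step 7**
Reactants: 14 vanillin
Product: 15 3-methoxy-4-(methoxymethoxy)benzaldehyde
Conditions: MOMCl, K2CO3, acetone, rt
Reagents that add atoms: chloromethyl methyl ether (MOMCl), COCCl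
Why: O-alkylation of the phenoxide (Williamson ether synthesis) masks the ring B phenol as an acid-labile, electron-donating ether.

**Step 8**
Reactants: 13 the salicylic acid; 15 3-methoxy-4-(methoxymethoxy)benzaldehyde
Product: 17 rac-6-[2-(tert-butyldimethylsilyloxy)ethyl]-2-[3-methoxy-4-(methoxymethoxy)phenyl]-5,7-bis(methoxymethoxy)-8-(3-methylbut-2-en-1-yl)-4H-1,3-benzodioxin-4-one, via bis-silylated acid 16 (not isolated)
Conditions: HMDS, TMSCl (cat.), THF, 50 °C, concentrate; then 15, TMSOTf (10 mol%), CH2Cl2, −78 °C; pyridine quench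
Reagents that add atoms: hexamethyldisilazane, C[Si](C)(C)N[Si](C)(C)C (trimethylsilyl groups of 16 only)
Why: silyl-triflate-catalysed condensation of a bis-silylated hydroxy acid with an aldehyde, the standard entry to 1,3-dioxan-4-ones, is driven by formation of hexamethyldisiloxane; the acetal carbon is formed racemic, which does not matter because it is ionised in step 10.

**Step 9**
Reactants: 17 the benzodioxinone
Product: 18 rac-tert-butyl(2-{2-[3-methoxy-4-(methoxymethoxy)phenyl]-5,7-bis(methoxymethoxy)-4-methylidene-8-(3-methylbut-2-en-1-yl)-4H-1,3-benzodioxin-6-yl}ethoxy)dimethylsilane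
Conditions: Cp2TiMe2 (2.5 equiv), toluene/THF, 65 °C, dark; filtration through basic alumina, used directly
Reagents that add atoms: dimethyltitanocene (Cp2TiMe2), [CH3-].[CH3-].[Ti+4].[cH-]1cccc1.[cH-]1cccc1
Why: Petasis methylenation: thermally generated Cp2Ti=CH2 converts the lactone carbonyl through an oxatitanacyclobutane into the exocyclic enol ether under non-basic conditions that spare the acetals, the silyl ether and the prenyl alkene.

**Step 10**
Reactants: 18 the enol acetal
Product: 19 (2S)-6-[2-(tert-butyldimethylsilyloxy)ethyl]-2-[3-methoxy-4-(methoxymethoxy)phenyl]-5,7-bis(methoxymethoxy)-8-(3-methylbut-2-en-1-yl)-2,3-dihydro-4H-chromen-4-one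
Conditions: chiral imidodiphosphorimidate Brønsted acid built from two 3,3'-diaryl-BINOL units with N-triflyl groups (aryl = 3,5-bis(trifluoromethyl)phenyl as first choice, 3 mol%), methallyltrimethylsilane (10 mol%, turns the acid into its silylated form), toluene, −60 °C; Et3N quench
Reagents that add atoms: none
Why: Proposed new method: the silylated chiral acid (a silylium ion pair) silylates the enol-ether oxygen O3 of 18, the C2–O3 bond ionises to an oxocarbenium ion (O1=C2, further stabilised by the 4-alkoxy-3-methoxyphenyl ring B) that stays tethered through O1 to the silyl enol ether of the aryl methyl ketone, the enol carbon (future C3) attacks C2, and the silyl group then passes from the new C4 carbonyl oxygen to the next molecule of 18. The closest known reaction types are the Lewis-acid-mediated Petasis–Ferrier rearrangement of 4-methylene-1,3-dioxanes to tetrahydropyran-4-ones, the chiral-phosphoric-acid-catalysed aza-Petasis–Ferrier rearrangement and confined-acid-catalysed additions of enol silanes to oxocarbenium ions, but a benzo-fused enol acetal has not been used in this way. Ring C closes in a 6-(enolendo)-endo-trig mode. The C2 stereocentre is set under catalyst control: both enantiomers of racemic 18 collapse to the same planar oxocarbenium ion, and the confined chiral counter-anion decides which face of C2 the enol attacks. The step needs ionisation of C2–O3 in preference to C2–O1 (only the former allows a six-membered closure), C- rather than O-attack of the enol (O-attack merely regenerates 18) and faster capture by the enol silane than by the C8 prenyl alkene, which the much higher nucleophilicity of the enol silane and the low temperature should secure. Anhydrous, base-free conditions should keep the MOM and TBS groups and prevent hydrolysis of the enol acetal.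

**Step 11**
Reactants: 19 the protected flavanone
Product: 20 laxiflorin, (2S)-5,7-dihydroxy-6-(2-hydroxyethyl)-2-(4-hydroxy-3-methoxyphenyl)-8-(3-methylbut-2-en-1-yl)-2,3-dihydro-4H-chromen-4-one
Conditions: HCl (1.25 M in MeOH), MeOH, 0 °C to rt
Reagents that add atoms: none
Why: acid-catalysed methanolysis removes the three aryl MOM acetals and the primary TBS ether in one operation, and mild acid without base should leave C2 untouched (no retro-oxa-Michael opening) and the prenyl group uncyclised.

**Compound list**
1 | resorcinol | Oc1cccc(O)c1 | starting material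
2 | 1,3-bis(methoxymethoxy)benzene | COCOc1cccc(OCOC)c1 | intermediate
3 | [2,6-bis(methoxymethoxy)phenyl]lithium | [Li]c1c(OCOC)cccc1OCOC | intermediate (not isolated)
4 | lithium 2-[2,6-bis(methoxymethoxy)phenyl]ethoxide | [Li]OCCc1c(OCOC)cccc1OCOC | intermediate (not isolated)
5 | tert-butyl{2-[2,6-bis(methoxymethoxy)phenyl]ethoxy}dimethylsilane | COCOc1cccc(OCOC)c1CCO[Si](C)(C)C(C)(C)C | intermediate
6 | 2-{4-[2-(tert-butyldimethylsilyloxy)ethyl]-3,5-bis(methoxymethoxy)phenyl}-4,4,5,5-tetramethyl-1,3,2-dioxaborolane | COCOc1cc(B2OC(C)(C)C(C)(C)O2)cc(OCOC)c1CCO[Si](C)(C)C(C)(C)C | intermediate (not isolated)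
7 | 4-[2-(tert-butyldimethylsilyloxy)ethyl]-3,5-bis(methoxymethoxy)phenol | COCOc1cc(O)cc(OCOC)c1CCO[Si](C)(C)C(C)(C)C | intermediate
8 | tert-butyl{2-[4-(1-ethoxyethoxy)-2,6-bis(methoxymethoxy)phenyl]ethoxy}dimethylsilane | CCOC(C)Oc1cc(OCOC)c(CCO[Si](C)(C)C(C)(C)C)c(OCOC)c1 | intermediate
9 | 2-lithio derivative of 8 | CCOC(C)Oc1cc(OCOC)c(CCO[Si](C)(C)C(C)(C)C)c(OCOC)c1[Li] | intermediate (not isolated)
10 | tert-butyl{2-[4-(1-ethoxyethoxy)-2,6-bis(methoxymethoxy)-3-(3-methylbut-2-en-1-yl)phenyl]ethoxy}dimethylsilane | CCOC(C)Oc1cc(OCOC)c(CCO[Si](C)(C)C(C)(C)C)c(OCOC)c1CC=C(C)C | intermediate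
11 | ring-lithiated derivative of 10 | CCOC(C)Oc1c([Li])c(OCOC)c(CCO[Si](C)(C)C(C)(C)C)c(OCOC)c1CC=C(C)C | intermediate (not isolated)
12 | 5-[2-(tert-butyldimethylsilyloxy)ethyl]-2-(1-ethoxyethoxy)-4,6-bis(methoxymethoxy)-3-(3-methylbut-2-en-1-yl)benzoic acid | CCOC(C)Oc1c(C(=O)O)c(OCOC)c(CCO[Si](C)(C)C(C)(C)C)c(OCOC)c1CC=C(C)C | intermediate (not isolated)
13 | 5-[2-(tert-butyldimethylsilyloxy)ethyl]-2-hydroxy-4,6-bis(methoxymethoxy)-3-(3-methylbut-2-en-1-yl)benzoic acid | OC(=O)c1c(O)c(CC=C(C)C)c(OCOC)c(CCO[Si](C)(C)C(C)(C)C)c1OCOC | intermediate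
14 | vanillin | COc1cc(C=O)ccc1O | starting material
15 | 3-methoxy-4-(methoxymethoxy)benzaldehyde | COCOc1ccc(C=O)cc1OC | intermediate
16 | trimethylsilyl 5-[2-(tert-butyldimethylsilyloxy)ethyl]-4,6-bis(methoxymethoxy)-3-(3-methylbut-2-en-1-yl)-2-(trimethylsilyloxy)benzoate | C[Si](C)(C)OC(=O)c1c(O[Si](C)(C)C)c(CC=C(C)C)c(OCOC)c(CCO[Si](C)(C)C(C)(C)C)c1OCOC | intermediate (not isolated)
17 | rac-6-[2-(tert-butyldimethylsilyloxy)ethyl]-2-[3-methoxy-4-(methoxymethoxy)phenyl]-5,7-bis(methoxymethoxy)-8-(3-methylbut-2-en-1-yl)-4H-1,3-benzodioxin-4-one | O=C1OC(c2ccc(OCOC)c(OC)c2)Oc2c(CC=C(C)C)c(OCOC)c(CCO[Si](C)(C)C(C)(C)C)c(OCOC)c21 | intermediate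
18 | rac-tert-butyl(2-{2-[3-methoxy-4-(methoxymethoxy)phenyl]-5,7-bis(methoxymethoxy)-4-methylidene-8-(3-methylbut-2-en-1-yl)-4H-1,3-benzodioxin-6-yl}ethoxy)dimethylsilane | C=C1OC(c2ccc(OCOC)c(OC)c2)Oc2c(CC=C(C)C)c(OCOC)c(CCO[Si](C)(C)C(C)(C)C)c(OCOC)c21 | intermediate
19 | (2S)-6-[2-(tert-butyldimethylsilyloxy)ethyl]-2-[3-methoxy-4-(methoxymethoxy)phenyl]-5,7-bis(methoxymethoxy)-8-(3-methylbut-2-en-1-yl)-2,3-dihydro-4H-chromen-4-one | COc1cc([C@@H]2CC(=O)c3c(OCOC)c(CCO[Si](C)(C)C(C)(C)C)c(OCOC)c(CC=C(C)C)c3O2)ccc1OCOC | intermediate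
20 | laxiflorin | COc1cc([C@@H]2CC(=O)c3c(O)c(CCO)c(O)c(CC=C(C)C)c3O2)ccc1O | target

**Step count.** Total: 11 steps. Longest linear sequence: 10 steps (steps 1–6 and 8–11, from resorcinol); step 7 is a one-step side branch.

**Steps most likely to fail**

1. Step 10 (Proposed new method). The ring closure may show poor facial selectivity if an uncatalysed or loosely ion-paired pathway competes. The oxocarbenium ion may also be intercepted by the prenyl alkene, or the enol acetal may simply hydrolyse. The fallback sets out from 13 and returns at 19. Acid 13 with excess MeLi (THF, 0 °C) should give the methyl ketone 1-{5-[2-(tert-butyldimethylsilyloxy)ethyl]-2-hydroxy-4,6-bis(methoxymethoxy)-3-(3-methylbut-2-en-1-yl)phenyl}ethanone F1. Condensation with N,N-dimethylformamide dimethyl acetal gives the enaminone F2, which closes with loss of dimethylamine (PPTS, toluene, warm) to the chromone F3. Rhodium-catalysed asymmetric 1,4-addition of the aryl pinacol boronate F4 to F3 ([Rh(OH)(cod)]2, an electron-poor chiral biaryl bisphosphine of the hand that gives 2S, aq. KOH, toluene) then gives 19. F4 is made from commercial 2-methoxy-4-(4,4,5,5-tetramethyl-1,3,2-dioxaborolan-2-yl)phenol with MOMCl and K2CO3. Step 11 follows unchanged.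

2. Step 9. The titanium reagent may open or ionise the acid-labile acylal instead of methylenating the hindered carbonyl, and the enol acetal may hydrolyse during isolation. The fallback sets out from 13 and returns at 19. The methyl ketone F1 (from 13 and MeLi as above) is condensed with aldehyde 15 (KOH, EtOH, rt, Claisen–Schmidt condensation) to the 2'-hydroxychalcone F5. F5 is then cyclised by enantioselective intramolecular oxa-Michael addition under a quinine- or quinidine-derived bifunctional thiourea (the pseudoenantiomer that delivers 2S; toluene, low temperature) to 19, with enrichment by crystallisation if needed.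

3. Step 6. Lateral deprotonation at the benzylic–allylic CH2 of the prenyl group may compete with ring metalation, and the MOM acetal ortho to the new carboxylic acid may be lost during unmasking. The fallback sets out from 10 and returns at 13. The ethoxyethyl group is removed first (PPTS, MeOH, 0 °C) to give the phenol 4-[2-(tert-butyldimethylsilyloxy)ethyl]-3,5-bis(methoxymethoxy)-2-(3-methylbut-2-en-1-yl)phenol F6. Magnesium-mediated ortho-formylation at the only free ortho position (MgCl2, Et3N, paraformaldehyde, MeCN, reflux) gives the salicylaldehyde F7. Pinnick oxidation (NaClO2, NaH2PO4, 2-methyl-2-butene, t-BuOH/H2O) then gives 13.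

**Further compounds**
F1 | step 10 | 1-{5-[2-(tert-butyldimethylsilyloxy)ethyl]-2-hydroxy-4,6-bis(methoxymethoxy)-3-(3-methylbut-2-en-1-yl)phenyl}ethanone | CC(=O)c1c(O)c(CC=C(C)C)c(OCOC)c(CCO[Si](C)(C)C(C)(C)C)c1OCOC
F2 | step 10 | (E)-1-{5-[2-(tert-butyldimethylsilyloxy)ethyl]-2-hydroxy-4,6-bis(methoxymethoxy)-3-(3-methylbut-2-en-1-yl)phenyl}-3-(dimethylamino)prop-2-en-1-one | CN(C)/C=C/C(=O)c1c(O)c(CC=C(C)C)c(OCOC)c(CCO[Si](C)(C)C(C)(C)C)c1OCOC
F3 | step 10 | 6-[2-(tert-butyldimethylsilyloxy)ethyl]-5,7-bis(methoxymethoxy)-8-(3-methylbut-2-en-1-yl)-4H-chromen-4-one | O=c1ccoc2c(CC=C(C)C)c(OCOC)c(CCO[Si](C)(C)C(C)(C)C)c(OCOC)c12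
F4 | step 10 | 2-[3-methoxy-4-(methoxymethoxy)phenyl]-4,4,5,5-tetramethyl-1,3,2-dioxaborolane | COCOc1ccc(B2OC(C)(C)C(C)(C)O2)cc1OC
F5 | step 9 | (E)-1-{5-[2-(tert-butyldimethylsilyloxy)ethyl]-2-hydroxy-4,6-bis(methoxymethoxy)-3-(3-methylbut-2-en-1-yl)phenyl}-3-[3-methoxy-4-(methoxymethoxy)phenyl]prop-2-en-1-one | COCOc1ccc(/C=C/C(=O)c2c(O)c(CC=C(C)C)c(OCOC)c(CCO[Si](C)(C)C(C)(C)C)c2OCOC)cc1OC
F6 | step 6 | 4-[2-(tert-butyldimethylsilyloxy)ethyl]-3,5-bis(methoxymethoxy)-2-(3-methylbut-2-en-1-yl)phenol | Oc1cc(OCOC)c(CCO[Si](C)(C)C(C)(C)C)c(OCOC)c1CC=C(C)C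
F7 | step 6 | 5-[2-(tert-butyldimethylsilyloxy)ethyl]-2-hydroxy-4,6-bis(methoxymethoxy)-3-(3-methylbut-2-en-1-yl)benzaldehyde | O=Cc1c(O)c(CC=C(C)C)c(OCOC)c(CCO[Si](C)(C)C(C)(C)C)c1OCOC
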